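Retrosynthetic overview
- The target is traced back to a 5,9-oxygen-bridged hydroazulene-4,6-dione. The operations on this stretch are C9 inversion, C6 ketone reduction, reductive opening of the temporary C5–O–C9 bridge, and conversion of the C4 ketone into C3=C4–CH3.
- The bridged dione comes from an acyclic diazo keto aldehyde. One Rh2(OAc)4-catalysed carbonyl ylide formation and intramolecular [3+2] cycloaddition onto a terminal allene forms C1–C5 and C9–C10 together, so ring A (five-membered) and ring B (seven-membered) close in the same operation.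
- Enabling feature: the methylene-bearing C10 lies between C1 and C9, so C1=C10=C18 is a latent allene. The oxygenated C9 and C5 (α to the oxygenated C6) are the termini of a six-membered carbonyl ylide made of C5, C6, C7, C8, C9 and O.
- The diazo compound comes from Regitz diazo transfer on a β-diketone, itself made from a side-chain methyl ketone and an allenic active ester. The methyl ketone comes from trans-selective alkylation and MeLi opening of a cis-γ-lactone.
- The lactone comes from catalytic asymmetric syn-crotylboration of 4-methylpent-4-enal. This sets C11 and C12, which relay to C7 and then to C1, C5 and C9.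

Key step: step 14

Remark (numbering):
- Ring A: C1 is the ring-fusion CH next to C10. C2 is CH2, C3 is =CH, C4 is =C(C17H3), and C5 is the ring-fusion CH next to C6.
- Ring B: C6 is CHOH, C7 is the CH that carries the side chain, C8 is CH2, C9 is CHOH, and C10 is C(=C18H2).
- Side chain: C11 is CH(C19H3), C12 is CHOAc, C13 and C14 are CH2, and C15 is C(=C16H2)(C20H3).

Remark (assumption): compounds 1, 2, 8 and 12 are taken as catalogue chemicals.

Step 1
Reactants: 1 4-methylpent-4-enal; 2 (Z)-crotylboronic acid pinacol ester
Product: 3 (3S,4S)-3,7-dimethylocta-1,7-dien-4-ol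
Conditions: (R)-3,3'-bis(2,4,6-triisopropylphenyl)-1,1'-binaphthyl-2,2'-diyl hydrogen phosphate (5 mol %), toluene, −30 °C; aqueous work-up
Reagents that add atoms: none
Why: Chiral-phosphoric-acid-catalysed asymmetric crotylboration, in which the closed chair transition state translates the (Z)-boronate geometry into the syn C11/C12 relationship and the (R)-catalyst should direct attack to the Re face of the aldehyde, which sets (11S,12S).

Step 2
Reactants: 3 (3S,4S)-3,7-dimethylocta-1,7-dien-4-ol
Product: 5 (3S,4S)-3,7-dimethyloct-7-ene-1,4-diol, via bis(dicyclohexylboryl) adduct 4 (not isolated)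
Conditions: Cy2BH (2.2 equiv), THF, 0 °C; then NaOH, H2O2, 0 °C to rt
Reagents that add atoms: hydrogen peroxide, OO
Why: Hydroboration–oxidation in which the bulky dialkylborane (the first equivalent is consumed by the hydroxyl group) should add to the monosubstituted vinyl group much faster than to the 1,1-disubstituted isopropenyl group, and no stereocenter is touched.

Step 3
Reactants: 5 (3S,4S)-3,7-dimethyloct-7-ene-1,4-diol
Product: 7 (4S,5S)-4-methyl-5-(3-methylbut-3-en-1-yl)oxolan-2-one, via lactol 6 (not isolated)
Conditions: 2,2,6,6-tetramethylpiperidine-1-oxyl (10 mol %), PhI(OAc)2 (2.5 equiv), CH2Cl2, rt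
Reagents that add atoms: none
Why: Nitroxyl-catalysed oxidative lactonisation, in which the primary alcohol is oxidised selectively, the aldehyde closes to lactol 6 and this is oxidised on to the γ-lactone, which ties C11 and C12 into a cis-4,5-disubstituted ring.

Step 4
Reactants: 7 (4S,5S)-4-methyl-5-(3-methylbut-3-en-1-yl)oxolan-2-one; 8 tert-butyl(2-iodoethoxy)dimethylsilane
Product: 9 (3S,4S,5S)-3-[2-(tert-butyldimethylsilyloxy)ethyl]-4-methyl-5-(3-methylbut-3-en-1-yl)oxolan-2-one
Conditions: LiN(i-Pr)2, THF, −78 °C; then 8, DMPU, −78 to −20 °C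
Reagents that add atoms: none
Why: Lactone enolate alkylation, in which the electrophile should enter anti to the cis-disposed ring methyl and alkyl groups, which sets C7 (S) trans to the methyl group.

Step 5
Reactants: 9 alkylated lactone
Product: 10 (3S,4S,5S)-3-[2-(tert-butyldimethylsilyloxy)ethyl]-5-hydroxy-4,8-dimethylnon-8-en-2-one (in equilibrium with its cyclic hemiketal)
Conditions: MeLi (1.05 equiv), THF, −78 °C; then H2O
Reagents that add atoms: methyllithium, [Li]C
Why: Mono-addition of an organolithium to a γ-lactone, in which the tetrahedral lithium hemiketal survives at −78 °C and collapses only on quenching, so that over-addition is avoided and C7, C11 and C12 stay untouched.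

Step 6
Reactants: 10 hydroxy ketone
Product: 11 (5S,6S,7S)-7-acetyl-9-(tert-butyldimethylsilyloxy)-2,6-dimethylnon-1-en-5-yl acetate
Conditions: Ac2O, pyridine, 4-(dimethylamino)pyridine (cat.), CH2Cl2, 0 °C
Reagents that add atoms: acetic anhydride, CC(=O)OC(C)=O
Why: Acylation of the secondary C12 hydroxyl of the open-chain tautomer drains the hemiketal equilibrium and installs the acetate of the target under conditions too mild to epimerise C7.

Step 7
Reactants: 12 methyl pent-4-ynoate
Product: 14 methyl hexa-4,5-dienoate, via propargylic amine 13 (not isolated)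
Conditions: (CH2O)n, Cy2NH, CuI (0.5 equiv), dioxane, reflux
Reagents that add atoms: formaldehyde (as paraformaldehyde), C=O
Why: Crabbé homologation, in which Mannich condensation to propargylic amine 13 followed by copper-mediated 1,5-hydride transfer and loss of the imine turns the terminal alkyne into the terminal allene.

Step 8
Reactants: 14 methyl hexa-4,5-dienoate
Product: 15 hexa-4,5-dienoic acid
Conditions: LiOH, THF–H2O, 0 °C; then 1 M HCl
Reagents that add atoms: lithium hydroxide, [Li+].[OH-]
Why: Ester saponification, in which the unconjugated allene should not be isomerised by cold aqueous LiOH.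

Step 9
Reactants: 15 hexa-4,5-dienoic acid
Product: 16 pentafluorophenyl hexa-4,5-dienoate
Conditions: C6F5OH, DCC, CH2Cl2, 0 °C to rt
Reagents that add atoms: pentafluorophenol, Oc1c(F)c(F)c(F)c(F)c1F
Why: Carbodiimide esterification gives an active ester that is reactive enough for C-acylation of a magnesium enolate.

Step 10
Reactants: 11 acetoxy methyl ketone; 16 pentafluorophenyl hexa-4,5-dienoate
Product: 17 (5S,6S,7S)-9-(tert-butyldimethylsilyloxy)-2,6-dimethyl-7-(3-oxoocta-6,7-dienoyl)non-1-en-5-yl acetate
Conditions: MgBr2·OEt2, i-Pr2NEt, CH2Cl2, rt; 1 M HCl work-up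
Reagents that add atoms: none
Why: Soft-enolisation crossed Claisen acylation, in which MgBr2-complexed 11 is deprotonated by the amine only at the unhindered methyl group (C5) and the magnesium enolate is C-acylated by the active ester under conditions that spare the acetate, the silyl ether and the C7 stereocenter.

Step 11
Reactants: 17 β-diketone
Product: 18 (5S,6S,7S)-9-(tert-butyldimethylsilyloxy)-7-(2-diazo-3-oxoocta-6,7-dienoyl)-2,6-dimethylnon-1-en-5-yl acetate
Conditions: 4-acetamidobenzenesulfonyl azide, Et3N, MeCN, 0 °C to rt
Reagents that add atoms: 4-acetamidobenzenesulfonyl azide, CC(=O)Nc1ccc(cc1)S(=O)(=O)N=[N+]=[N-]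
Why: Regitz diazo transfer to the acidic C5 methylene of the β-diketone.

Step 12
Reactants: 18 silyl-protected diazo diketone
Product: 19 (5S,6S,7S)-7-(2-diazo-3-oxoocta-6,7-dienoyl)-9-hydroxy-2,6-dimethylnon-1-en-5-yl acetate
Conditions: HF·pyridine, THF–pyridine, 0 °C
Reagents that add atoms: none
Why: Fluoride-mediated desilylation under buffered conditions that the acceptor-stabilised diazo group, the acetate and the allene should tolerate.

Step 13
Reactants: 19 diazo alcohol
Product: 20 (5S,6S,7S)-7-(2-diazo-3-oxoocta-6,7-dienoyl)-2,6-dimethyl-9-oxonon-1-en-5-yl acetate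
Conditions: Dess–Martin periodinane, CH2Cl2, 0 °C to rt
Reagents that add atoms: none
Why: Dess–Martin oxidation of the primary alcohol under neutral conditions that leave the 2-diazo-1,3-diketone and C7 untouched.

Step 14
Reactants: 20 diazo keto aldehyde
Product: 22 5,9-oxygen-bridged hydroazulene-4,6-dione (C10 exocyclic methylene; bridge on the face of the C7 side chain and of C2; H-1 on the opposite face; 12-acetate), via carbonyl ylide 21 (not isolated)
Conditions: Rh2(OAc)4 (2 mol %), benzene, 80 °C, slow addition of 20 (final 5 mM)
Reagents that add atoms: none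
Why: Rh2(OAc)4 releases N2 from 20 and the electrophilic diacyl carbenoid at C5 is captured by a lone pair of the C9 aldehyde oxygen (six-membered closure, faster than attack on the remote allene) to give the acyl-stabilised cyclic carbonyl ylide 21, and this 1,3-dipole then adds suprafacially across the internal C1=C10 π bond of the allene in a concerted [3+2] cycloaddition that makes C1–C5 and C9–C10 and leaves C10=C18 as the exocyclic methylene. The closest known reaction type is the rhodium carbenoid/carbonyl ylide formation–intramolecular 1,3-dipolar cycloaddition cascade of γ-carbonyl 2-diazo-1,3-dicarbonyl compounds with tethered unactivated π bonds, and allenes are known dipolarophiles for such ylides. Ring A closes in the fused mode through the three-atom tether C2–C3–C4, and ring B (C1–C10–C9–C8–C7–C6–C5) closes at the same moment as the carbocyclic perimeter of the new 8-oxabicyclo[3.2.1]octane, whose oxygen bridge is temporary. C5 and C9 are set together because the oxygen can bridge only one face, C1 is set by the short tether, which can span C5 and C1 only with C2 exo (syn to oxygen, H-1 endo), and the absolute sense comes from C7, whose branched side chain stays pseudo-equatorial so that the allene folds onto the opposite face of the dipole. The step needs chemoselectivity for ylide formation over cyclopropanation or C–H insertion (secured by the 1,4-relationship of the C6 and C9 carbonyl groups and by slow addition at high dilution) and for the internal over the terminal allene π bond (secured by the tether length), while the isopropenyl group and the acetate are too remote to interfere.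

Step 15
Reactants: 22 bridged dione
Product: 23 C4 enol triflate of 22 (C3=C4)
Conditions: KN(SiMe3)2 (1.05 equiv), THF, −78 °C; then PhNTf2
Reagents that add atoms: N-phenylbis(trifluoromethanesulfonimide), O=S(=O)(N(c1ccccc1)S(=O)(=O)C(F)(F)F)C(F)(F)F
Why: Kinetic enolisation and O-sulfonylation, in which the quaternary C5 lets the cyclopentanone enolise only towards C3 and these methylene protons are far more accessible than the tertiary C7–H of the other ketone or the acetate protons.

Step 16
Reactants: 23 enol triflate
Product: 24 5,9-oxygen-bridged 4-methylhydroazul-3-en-6-one (same configuration as 22)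
Conditions: Me2Zn, Pd(PPh3)4 (5 mol %), THF, 0 °C to rt
Reagents that add atoms: dimethylzinc, C[Zn]C
Why: Negishi cross-coupling of the alkenyl triflate introduces C17 and fixes the C3=C4 double bond, and Me2Zn should not add to the hindered ketone or to the acetate.

Step 17
Reactants: 24 bridged methylcyclopentene ketone
Product: 25 trans-fused (1R,5S,7S,9S)-9-hydroxy-6-ketone (9-epi series, 12-acetate)
Conditions: SmI2 (2.2 equiv), H2O (10 equiv), THF, −78 °C
Reagents that add atoms: none
Why: Reductive cleavage of an α-alkoxy ketone by SmI2, in which two electrons expel the C5–O bond (α to the C6 ketone and allylic) and free the C9 alkoxide, and the trivalent samarium enolate, held by this alkoxide on the former bridge face, should be protonated at C5 by samarium-bound water from that face (overall retention), which sets the trans ring fusion, while the low temperature should prevent drift of C3=C4 into conjugation.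

Step 18
Reactants: 25 hydroxy ketone
Product: 26 (1R,5S,6R,7S,9S)-6,9-diol (9-epimer of the target)
Conditions: NaBH4, CeCl3·7H2O, MeOH, −78 °C
Reagents that add atoms: none
Why: Luche reduction, in which hydride should reach the C6 carbonyl from the face opposite the bulky C7 side chain, which places the C6 hydroxyl cis to that chain (6R), and the cerium medium avoids enolisation at C5.

Step 19
Reactants: 26 9-epi-diol
Product: 27 (9R)-9-O-chloroacetate of the target
Conditions: ClCH2CO2H, PPh3, DIAD, toluene, 0 °C
Reagents that add atoms: chloroacetic acid, OC(=O)CCl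
Why: Mitsunobu reaction, in which the allylic C9 hydroxyl should be activated in preference to the C6 hydroxyl (flanked by two tertiary carbons) and the carboxylate displaces it by SN2 from the open face, which inverts C9 to (R).

Step 20
Reactants: 27 chloroacetate
Product: 28 target (1R,5S,6R,7S,9R,11S,12S)
Conditions: K2CO3 (0.1 equiv), MeOH, −10 °C
Reagents that add atoms: none
Why: Chemoselective transesterification, in which the activated chloroacetate should undergo methanolysis far faster than the secondary acetate, so only the C9 ester is removed and no stereocenter is touched.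

Compound list
1 | 4-methylpent-4-enal | C=C(C)CCC=O | starting material
2 | (Z)-crotylboronic acid pinacol ester | C/C=C\CB1OC(C)(C)C(C)(C)O1 | starting material
3 | (3S,4S)-3,7-dimethylocta-1,7-dien-4-ol | C=C(C)CC[C@H](O)[C@@H](C)C=C | intermediate
4 | bis(dicyclohexylboryl) adduct (O-borinate, primary C-borane) | C=C(C)CC[C@H](OB(C1CCCCC1)C1CCCCC1)[C@@H](C)CCB(C1CCCCC1)C1CCCCC1 | intermediate
5 | (3S,4S)-3,7-dimethyloct-7-ene-1,4-diol | C=C(C)CC[C@H](O)[C@@H](C)CCO | intermediate
6 | lactol of 5 | C=C(C)CC[C@@H]1OC(O)C[C@@H]1C | intermediate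
7 | (4S,5S)-4-methyl-5-(3-methylbut-3-en-1-yl)oxolan-2-one | C=C(C)CC[C@@H]1OC(=O)C[C@@H]1C | intermediate
8 | tert-butyl(2-iodoethoxy)dimethylsilane | ICCO[Si](C)(C)C(C)(C)C | starting material
9 | (3S,4S,5S)-3-[2-(tert-butyldimethylsilyloxy)ethyl]-4-methyl-5-(3-methylbut-3-en-1-yl)oxolan-2-one | C=C(C)CC[C@@H]1OC(=O)[C@@H](CCO[Si](C)(C)C(C)(C)C)[C@@H]1C | intermediate
10 | (3S,4S,5S)-3-[2-(tert-butyldimethylsilyloxy)ethyl]-5-hydroxy-4,8-dimethylnon-8-en-2-one | C=C(C)CC[C@H](O)[C@@H](C)[C@H](CCO[Si](C)(C)C(C)(C)C)C(C)=O | intermediate
11 | (5S,6S,7S)-7-acetyl-9-(tert-butyldimethylsilyloxy)-2,6-dimethylnon-1-en-5-yl acetate | C=C(C)CC[C@H](OC(C)=O)[C@@H](C)[C@H](CCO[Si](C)(C)C(C)(C)C)C(C)=O | intermediate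
12 | methyl pent-4-ynoate | C#CCCC(=O)OC | starting material
13 | methyl 6-(dicyclohexylamino)hex-4-ynoate | COC(=O)CCC#CCN(C1CCCCC1)C1CCCCC1 | intermediate
14 | methyl hexa-4,5-dienoate | C=C=CCCC(=O)OC | intermediate
15 | hexa-4,5-dienoic acid | C=C=CCCC(=O)O | intermediate
16 | pentafluorophenyl hexa-4,5-dienoate | C=C=CCCC(=O)Oc1c(F)c(F)c(F)c(F)c1F | intermediate
17 | β-diketone, (5S,6S,7S)-9-(tert-butyldimethylsilyloxy)-2,6-dimethyl-7-(3-oxoocta-6,7-dienoyl)non-1-en-5-yl acetate | C=C(C)CC[C@H](OC(C)=O)[C@@H](C)[C@H](CCO[Si](C)(C)C(C)(C)C)C(=O)CC(=O)CCC=C=C | intermediate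
18 | silyl-protected 2-diazo-1,3-diketone | C=C(C)CC[C@H](OC(C)=O)[C@@H](C)[C@H](CCO[Si](C)(C)C(C)(C)C)C(=O)C(=[N+]=[N-])C(=O)CCC=C=C | intermediate
19 | diazo alcohol | C=C(C)CC[C@H](OC(C)=O)[C@@H](C)[C@H](CCO)C(=O)C(=[N+]=[N-])C(=O)CCC=C=C | intermediate
20 | diazo keto aldehyde | C=C(C)CC[C@H](OC(C)=O)[C@@H](C)[C@H](CC=O)C(=O)C(=[N+]=[N-])C(=O)CCC=C=C | intermediate
21 | six-membered carbonyl ylide (C5, C6, C7, C8, C9, O) | C=C(C)CC[C@H](OC(C)=O)[C@@H](C)[C@@H]1CC=[O+][C-](C(=O)CCC=C=C)C1=O | intermediate
22 | 5,9-oxygen-bridged hydroazulene-4,6-dione | C=C(C)CC[C@H](OC(C)=O)[C@@H](C)[C@@H]1C[C@@H]2O[C@@]3(C1=O)C(=O)CC[C@H]3C2=C | intermediate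
23 | C4 enol triflate of 22 | C=C(C)CC[C@H](OC(C)=O)[C@@H](C)[C@@H]1C[C@@H]2O[C@@]3(C1=O)C(OS(=O)(=O)C(F)(F)F)=CC[C@H]3C2=C | intermediate
24 | 5,9-oxygen-bridged 4-methylhydroazul-3-en-6-one | C=C(C)CC[C@H](OC(C)=O)[C@@H](C)[C@@H]1C[C@@H]2O[C@@]3(C1=O)C(C)=CC[C@H]3C2=C | intermediate
25 | trans-fused 9-epi-9-hydroxy-6-ketone | C=C(C)CC[C@H](OC(C)=O)[C@@H](C)[C@@H]1C[C@H](O)C(=C)[C@@H]2CC=C(C)[C@H]2C1=O | intermediate
26 | 9-epi-6,9-diol | C=C(C)CC[C@H](OC(C)=O)[C@@H](C)[C@@H]1C[C@H](O)C(=C)[C@@H]2CC=C(C)[C@H]2[C@@H]1O | intermediate
27 | (9R)-9-O-chloroacetate | C=C(C)CC[C@H](OC(C)=O)[C@@H](C)[C@@H]1C[C@@H](OC(=O)CCl)C(=C)[C@@H]2CC=C(C)[C@H]2[C@@H]1O | intermediate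
28 | target CNP0327794.2 | C=C(C)CC[C@H](OC(C)=O)[C@@H](C)[C@@H]1C[C@@H](O)C(=C)[C@@H]2CC=C(C)[C@H]2[C@@H]1O | target

Total step count: 20. Longest linear sequence: 17 steps (steps 1–6 and 10–20).

Steps most likely to fail

1. Step 17.
What may go wrong: the samarium enolate is protonated from the open face, away from the released alkoxide, which would give the cis ring fusion. Alternatively, the C3=C4 bond drifts into conjugation with the ketone.
Fallback (a hydride relay in place of enolate protonation, setting out from 24 and coming back at 25): NaBH4 in MeOH at −40 °C should deliver hydride to C6 of 24 from the oxygen-bridge face, because the other face is shielded by the C1–C10 bridge. This gives the bridged C6-epimeric alcohol F1. BF3·OEt2 in CH2Cl2 at −78 °C should then ionise the tertiary allylic C5–O bond. That triggers a pinacol-type 1,2-shift of the same hydrogen from C6 to C5 on the bridge face, which gives 25 with the trans fusion and without an enolate.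

2. Step 14.
What may go wrong: the carbenoid is intercepted by the allene (cyclopropanation). Alternatively, the ylide undergoes proton shift or dimerisation because the unactivated allene adds too slowly.
Fallback (an alkyne trap with later unveiling of the methylene, setting out from 11 and coming back at 22):
- The dianion of pent-4-ynoic acid (n-BuLi, 2 equiv) is alkylated with ICH2SiMe3 to give 6-(trimethylsilyl)hex-4-ynoic acid F2. This is converted with C6F5OH and DCC into its pentafluorophenyl ester F3.
- Acylation of 11 as in step 10 gives the propargylsilane β-diketone F4. The operations of steps 11 to 13 then give the diazo diketone F5, the diazo alcohol F6 and the diazo aldehyde F7.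
- Rh2(OAc)4 in hot benzene should give, with the more reliable tethered alkyne as dipolarophile, the bridged allylsilane F8 (C1=C10).
- Protodesilylation with CF3CO2H (1 equiv, CH2Cl2, −20 °C) should protonate C1 with allylic shift. Only the cis-fused bicyclo[3.3.0] arrangement (H-1 endo) is attainable, so the product is 22.

3. Step 19.
What may go wrong: SN2' attack of the carboxylate at C18, elimination to a diene, or competing activation of the C6 hydroxyl.
Fallback (oxidation and directed reduction in place of displacement, setting out from 26 and coming back at 28): MnO2 in CH2Cl2 should oxidise only the allylic C9 alcohol to the α-methylene ketone F9. Me4NBH(OAc)3 in MeCN–AcOH at −20 °C, bound to the C6 hydroxyl, should deliver hydride across the ring to the same face of the C9 carbonyl. This places the new hydroxyl on the opposite face (9R) and gives 28 directly.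

Further compounds
F1 | step 17 | bridged C6-epimeric alcohol (H-6 on the bridge face) | C=C(C)CC[C@H](OC(C)=O)[C@@H](C)[C@@H]1C[C@@H]2O[C@@]3([C@H]1O)C(C)=CC[C@H]3C2=C
F2 | step 14 | 6-(trimethylsilyl)hex-4-ynoic acid | OC(=O)CCC#CC[Si](C)(C)C
F3 | step 14 | pentafluorophenyl 6-(trimethylsilyl)hex-4-ynoate | C[Si](C)(C)CC#CCCC(=O)Oc1c(F)c(F)c(F)c(F)c1F
F4 | step 14 | propargylsilane β-diketone | C=C(C)CC[C@H](OC(C)=O)[C@@H](C)[C@H](CCO[Si](C)(C)C(C)(C)C)C(=O)CC(=O)CCC#CC[Si](C)(C)C
F5 | step 14 | propargylsilane diazo diketone | C=C(C)CC[C@H](OC(C)=O)[C@@H](C)[C@H](CCO[Si](C)(C)C(C)(C)C)C(=O)C(=[N+]=[N-])C(=O)CCC#CC[Si](C)(C)C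
F6 | step 14 | propargylsilane diazo alcohol | C=C(C)CC[C@H](OC(C)=O)[C@@H](C)[C@H](CCO)C(=O)C(=[N+]=[N-])C(=O)CCC#CC[Si](C)(C)C
F7 | step 14 | propargylsilane diazo aldehyde | C=C(C)CC[C@H](OC(C)=O)[C@@H](C)[C@H](CC=O)C(=O)C(=[N+]=[N-])C(=O)CCC#CC[Si](C)(C)C
F8 | step 14 | bridged allylsilane (C1=C10, C18H2SiMe3) | C=C(C)CC[C@H](OC(C)=O)[C@@H](C)[C@@H]1C[C@@H]2O[C@@]3(C1=O)C(=O)CCC3=C2C[Si](C)(C)C
F9 | step 19 | 6-hydroxy-9-oxo α-methylene ketone | C=C(C)CC[C@H](OC(C)=O)[C@@H](C)[C@@H]1CC(=O)C(=C)[C@@H]2CC=C(C)[C@H]2[C@@H]1O
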